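**Plan**

- Numbering (elemane): C1=C2 vinyl, C10 quaternary, C9, C8 (ester O), C7, C6 (lactone O), C5, C4(=C3)–C15 hydroxypropenyl, C11(=C13)–C12 lactone carbonyl.
- Retrosynthetic cuts, in order: C8–O acyl bond (side chain); C11=C13 methylene; O–C12 lactone bond; ring bond C5–C6 (carbonyl-ene); C7–C8 (Evans aldol); C10–C5 (copper-catalysed allylic substitution).
- Enabling feature: on the cyclohexane C5–C10, C6 carries O and the neighbouring C5 carries an alk-1-en-2-yl group, trans to each other. This homoallylic alcohol unit O–C6–C5–C4(=C3H2) is the isopulegol-type retron of an ene closure of an acyclic C6 aldehyde onto a C5=C4 alkene.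
- Forward: a Z-alkenylboronate and an allylic phosphate are joined at C10; an aldol adds C6, C7, C11 and C12; the cyclohexane closes in step 14, the γ-lactone in step 15; then methylene, ester, deprotection.
- Stereochemistry: C10 from a chiral NHC–copper catalyst; C7 and C8 from (R)-4-benzyloxazolidinone; C5 and C6 from the chair transition state of the ene step; the side-chain centre from (R)-Roche ester; the Z alkene from anti-carbomagnesiation.

Key step: step 14

Remark: the structure is taken as drawn, with the C10 vinyl group cis to the C5 side chain (10R); the antipode of the chiral NHC ligand in step 7 is the one that gives 10R.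

**Route**

Step 1
Reactants: 1 prop-2-yn-1-ol
Product: 3 (2Z)-3-iodo-2-methylprop-2-en-1-ol, via alkenylmagnesium alkoxide 2 (not isolated)
Conditions: MeMgBr (2.5 equiv), CuI (10 mol%), Et2O, 0 °C → rt; then I2, Et2O, −10 °C
Reagents that add atoms: methylmagnesium bromide, C[Mg]Br; iodine, II
Why: Copper-catalysed anti-carbomagnesiation of the magnesium alkoxide puts methyl on C2 and magnesium on C3 cis to the CH2O group in a five-membered chelate, and iodinolysis with retention should give the Z iodide.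

Step 2
Reactants: 3 (2Z)-3-iodo-2-methylprop-2-en-1-ol
Product: 4 tert-butyl{[(2Z)-3-iodo-2-methylprop-2-en-1-yl]oxy}diphenylsilane
Conditions: TBDPSCl, imidazole, CH2Cl2, rt
Reagents that add atoms: tert-butyl(chloro)diphenylsilane, CC(C)(C)[Si](Cl)(c1ccccc1)c1ccccc1
Why: Standard silylation of a primary allylic alcohol; this robust ether should outlast the later cleavage of a triethylsilyl ether.

Step 3
Reactants: 4 tert-butyl{[(2Z)-3-iodo-2-methylprop-2-en-1-yl]oxy}diphenylsilane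
Product: 6 tert-butyl{[(2Z)-2-methyl-3-(4,4,5,5-tetramethyl-1,3,2-dioxaborolan-2-yl)prop-2-en-1-yl]oxy}diphenylsilane, via alkenyllithium 5 (not isolated)
Conditions: tBuLi (2.1 equiv), Et2O, −78 °C; then iPrOB(pin), −78 °C → rt
Reagents that add atoms: 2-isopropoxy-4,4,5,5-tetramethyl-1,3,2-dioxaborolane, CC(C)OB1OC(C)(C)C(C)(C)O1
Why: Iodine–lithium exchange and borylation both proceed with retention of alkene geometry, and the low temperature should suppress oxygen-to-carbon silyl migration in 5.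

Step 4
Reactants: 7 ethyl but-2-ynoate; 8 (1,3-dioxolan-2-ylmethyl)magnesium bromide
Product: 9 ethyl (2E)-4-(1,3-dioxolan-2-yl)-3-methylbut-2-enoate
Conditions: 8, CuBr·SMe2 (1.1 equiv), THF, −40 °C; then 7, −78 °C
Reagents that add atoms: none
Why: Syn carbocupration of the ynoate followed by protonation with retention should place the new carbon group trans to the ester (E enoate).

Step 5
Reactants: 9 ethyl (2E)-4-(1,3-dioxolan-2-yl)-3-methylbut-2-enoate
Product: 10 (2E)-4-(1,3-dioxolan-2-yl)-3-methylbut-2-en-1-ol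
Conditions: iBu2AlH (2.2 equiv), CH2Cl2, −78 °C
Reagents that add atoms: none
Why: 1,2-Reduction of an enoate to the allylic alcohol; the acetal and the alkene geometry are not touched.

Step 6
Reactants: 10 (2E)-4-(1,3-dioxolan-2-yl)-3-methylbut-2-en-1-ol
Product: 11 (2E)-4-(1,3-dioxolan-2-yl)-3-methylbut-2-en-1-yl diethyl phosphate
Conditions: ClP(O)(OEt)2, Et3N, DMAP (cat.), CH2Cl2, 0 °C
Reagents that add atoms: diethyl chlorophosphate, CCOP(=O)(Cl)OCC
Why: O-Phosphorylation of a primary allylic alcohol gives the leaving group used in copper-catalysed allylic substitution.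

Step 7
Reactants: 11 (2E)-4-(1,3-dioxolan-2-yl)-3-methylbut-2-en-1-yl diethyl phosphate; 6 tert-butyl{[(2Z)-2-methyl-3-(4,4,5,5-tetramethyl-1,3,2-dioxaborolan-2-yl)prop-2-en-1-yl]oxy}diphenylsilane
Product: 12 tert-butyl{[(2Z,4R)-4-(1,3-dioxolan-2-ylmethyl)-2,4-dimethylhexa-2,5-dien-1-yl]oxy}diphenylsilane
Conditions: CuCl (10 mol%), chiral sulfonate-bearing imidazolinium salt (NHC precursor, 11 mol%), NaOMe (2 equiv), 6 (1.5 equiv), THF, 22 → 50 °C
Reagents that add atoms: none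
Why: Enantioselective copper-catalysed allylic substitution: methoxide-activated transfer of the alkenyl group from boron to the chiral NHC–copper complex and γ-selective (SN2') addition to the E phosphate should form the C10 quaternary centre beside a new vinyl group, with the ligand antipode fixing 10R and the Z geometry of the alkenyl group retained.

Step 8
Reactants: 12 tert-butyl{[(2Z,4R)-4-(1,3-dioxolan-2-ylmethyl)-2,4-dimethylhexa-2,5-dien-1-yl]oxy}diphenylsilane
Product: 13 (3R,4Z)-6-[(tert-butyldiphenylsilyl)oxy]-3-ethenyl-3,5-dimethylhex-4-enal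
Conditions: 1 M HCl, THF, rt
Reagents that add atoms: water, O
Why: Acid hydrolysis of the dioxolane frees the C8 aldehyde; the primary tert-butyldiphenylsilyl ether and the skipped diene should tolerate dilute acid.

Step 9
Reactants: 14 4-tert-butoxy-4-oxobutanoic acid; 15 (4R)-4-benzyl-1,3-oxazolidin-2-one
Product: 17 tert-butyl 4-[(4R)-4-benzyl-2-oxo-1,3-oxazolidin-3-yl]-4-oxobutanoate, via mixed pivalic anhydride 16 (not isolated)
Conditions: 14, PivCl, Et3N, THF, −20 °C; then LiCl, 15, −20 °C → rt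
Reagents that add atoms: none
Why: N-Acylation of the oxazolidinone through the mixed anhydride, which is attacked at the less hindered succinyl carbonyl.

Step 10
Reactants: 17 tert-butyl 4-[(4R)-4-benzyl-2-oxo-1,3-oxazolidin-3-yl]-4-oxobutanoate; 13 (3R,4Z)-6-[(tert-butyldiphenylsilyl)oxy]-3-ethenyl-3,5-dimethylhex-4-enal
Product: 19 tert-butyl (3R,4S,6R,7Z)-3-{[(4R)-4-benzyl-2-oxo-1,3-oxazolidin-3-yl]carbonyl}-9-[(tert-butyldiphenylsilyl)oxy]-6-ethenyl-4-hydroxy-6,8-dimethylnon-7-enoate, via Z boron enolate 18 (not isolated)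
Conditions: 17, Bu2BOTf, iPr2NEt, CH2Cl2, 0 °C; then 13, −78 → 0 °C; then H2O2, MeOH, pH 7 buffer
Reagents that add atoms: none
Why: Evans syn aldol: the Z boron enolate reacts through a closed Zimmerman–Traxler chair on the face opposite the benzyl group of the (R)-auxiliary, which should set C7 and C8 (locants 3R,4S) in the syn relation that becomes trans on the ring, the remote quaternary centre having no influence.

Step 11
Reactants: 19 aldol adduct
Product: 20 tert-butyl (3R,4S,6R,7Z)-3-{[(4R)-4-benzyl-2-oxo-1,3-oxazolidin-3-yl]carbonyl}-9-[(tert-butyldiphenylsilyl)oxy]-6-ethenyl-6,8-dimethyl-4-[(triethylsilyl)oxy]non-7-enoate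
Conditions: TESOTf, 2,6-lutidine, CH2Cl2, −78 → 0 °C
Reagents that add atoms: triethylsilyl trifluoromethanesulfonate, CC[Si](CC)(CC)OS(=O)(=O)C(F)(F)F
Why: Silylation of the hindered secondary aldol hydroxyl blocks retro-aldol and lactonisation and gives a group that can later be removed beside the tert-butyldiphenylsilyl ether.

Step 12
Reactants: 20 triethylsilyl ether of the aldol adduct
Product: 21 tert-butyl (3S,4S,6R,7Z)-9-[(tert-butyldiphenylsilyl)oxy]-6-ethenyl-3-(hydroxymethyl)-6,8-dimethyl-4-[(triethylsilyl)oxy]non-7-enoate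
Conditions: LiBH4, MeOH (1 equiv), Et2O, 0 °C
Reagents that add atoms: none
Why: Reductive removal of the auxiliary: hydride attacks the activated exocyclic imide carbonyl, while the tert-butyl ester should be too hindered to react at 0 °C.

Step 13
Reactants: 21 primary alcohol
Product: 22 tert-butyl (3R,4S,6R,7Z)-9-[(tert-butyldiphenylsilyl)oxy]-6-ethenyl-3-formyl-6,8-dimethyl-4-[(triethylsilyl)oxy]non-7-enoate
Conditions: Dess–Martin periodinane, CH2Cl2, 0 °C → rt
Reagents that add atoms: none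
Why: Dess–Martin oxidation is non-basic, so the α-stereocentre (C7) and the β-silyloxy group of the aldehyde should survive; 22 is used at once.

Step 14
Reactants: 22 tert-butyl (3R,4S,6R,7Z)-9-[(tert-butyldiphenylsilyl)oxy]-6-ethenyl-3-formyl-6,8-dimethyl-4-[(triethylsilyl)oxy]non-7-enoate
Product: 23 tert-butyl 2-[(1S,2R,3R,4R,6S)-3-{3-[(tert-butyldiphenylsilyl)oxy]prop-1-en-2-yl}-4-ethenyl-2-hydroxy-4-methyl-6-[(triethylsilyl)oxy]cyclohexyl]acetate
Conditions: Me2AlCl (2 equiv), CH2Cl2, −78 → −40 °C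
Reagents that add atoms: none
Why: Me2AlCl binds the aldehyde oxygen, and the activated C6 carbonyl is attacked by C5 of the Z-trisubstituted alkene in a concerted but asynchronous type 1 intramolecular carbonyl-ene reaction, in which a hydrogen of the C4 methyl group passes to oxygen and the double bond moves to C4=C3. The closest known reaction is the Lewis acid cyclisation of citronellal to isopulegol. The carbocycle C5–C6–C7–C8–C9–C10 closes in a 6-exo mode with both the C=O and the C=C bond exocyclic to the new ring, through a chair in which the C7 acetate arm, the C8 silyloxy group and the C10 methyl group are equatorial and the C10 vinyl group is axial. C6 is set by the equatorial placement of the aluminium-bound oxygen (an axial C–O would be syn-diaxial to the C10 vinyl group) and C5 by the equatorial placement of the alkene, so the new C6–O and C5–C4 bonds should be trans to each other and to their neighbours, as in the target. The step needs hydrogen transfer from the methyl and not from the silyloxymethyl group: the Z geometry puts the methyl cis to H5 and within reach of the equatorial oxygen, while the CH2OSi group is held on the far side next to C10. The vinyl group has no allylic hydrogen and cannot compete, and Me2AlCl scavenges protons, so the tert-butyl ester and both silyl ethers should survive at low temperature.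

Step 15
Reactants: 23 ene product
Product: 24 (3aS,4S,6R,7R,7aR)-7-{3-[(tert-butyldiphenylsilyl)oxy]prop-1-en-2-yl}-6-ethenyl-6-methyl-4-[(triethylsilyl)oxy]hexahydro-1-benzofuran-2(3H)-one
Conditions: KOtBu (0.2 equiv), THF, 0 °C
Reagents that add atoms: none
Why: Base-catalysed lactonisation: the C6 alkoxide attacks the ester carbonyl (5-exo-trig) to close the trans-fused γ-lactone and releases tert-butoxide, which carries the chain; the diequatorial 1,3-related oxygens are too far apart for silyl migration.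

Step 16
Reactants: 24 saturated lactone
Product: 27 (3aS,4S,6R,7R,7aR)-7-{3-[(tert-butyldiphenylsilyl)oxy]prop-1-en-2-yl}-6-ethenyl-6-methyl-3-methylidene-4-[(triethylsilyl)oxy]hexahydro-1-benzofuran-2(3H)-one, via Mannich base 25 (not isolated), via ammonium iodide 26 (not isolated)
Conditions: LiN(iPr)2, THF, −78 °C; Me2N=CH2 I (Eschenmoser's salt), −78 °C → rt; then MeI, MeOH, rt; then NaHCO3 (aq), CH2Cl2
Reagents that add atoms: N,N-dimethylmethaniminium iodide, C=[N+](C)C.[I-]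
Why: α-Methylenation of a γ-lactone: Mannich reaction of the lactone enolate, quaternisation and E1cB loss of trimethylamine; C11 is the only enolisable position and ends up sp2.

Step 17
Reactants: 27 α-methylene lactone triethylsilyl ether
Product: 28 (3aR,4S,6R,7R,7aR)-7-{3-[(tert-butyldiphenylsilyl)oxy]prop-1-en-2-yl}-6-ethenyl-4-hydroxy-6-methyl-3-methylidenehexahydro-1-benzofuran-2(3H)-one
Conditions: PPTS (0.2 equiv), MeOH/CH2Cl2, 0 °C → rt
Reagents that add atoms: none
Why: Mild acid methanolysis cleaves the triethylsilyl ether far faster than the primary tert-butyldiphenylsilyl ether, and without base methanol should not add to the methylene lactone.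

Step 18
Reactants: 29 methyl (2R)-3-hydroxy-2-methylpropanoate
Product: 30 methyl (2R)-3-[(tert-butyldimethylsilyl)oxy]-2-methylpropanoate
Conditions: TBSCl, imidazole, CH2Cl2, rt
Reagents that add atoms: tert-butyl(chloro)dimethylsilane, CC(C)(C)[Si](C)(C)Cl
Why: Standard silylation of the primary alcohol of the Roche ester; the stereocentre is not involved.

Step 19
Reactants: 30 methyl (2R)-3-[(tert-butyldimethylsilyl)oxy]-2-methylpropanoate
Product: 31 (2R)-3-[(tert-butyldimethylsilyl)oxy]-2-methylpropanoic acid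
Conditions: LiOH, THF/MeOH/H2O, 0 °C → rt; then 1 M HCl to pH 4
Reagents that add atoms: lithium hydroxide, [Li+].[OH-]
Why: Saponification at low temperature, under which β-elimination and epimerisation of the α-centre should be slow.

Step 20
Reactants: 28 C8 alcohol; 31 (2R)-3-[(tert-butyldimethylsilyl)oxy]-2-methylpropanoic acid
Product: 33 (3aR,4S,6R,7R,7aR)-7-{3-[(tert-butyldiphenylsilyl)oxy]prop-1-en-2-yl}-6-ethenyl-6-methyl-3-methylidene-2-oxooctahydro-1-benzofuran-4-yl (2R)-3-[(tert-butyldimethylsilyl)oxy]-2-methylpropanoate, via mixed aroyl anhydride 32 (not isolated)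
Conditions: 31, 2,4,6-trichlorobenzoyl chloride, Et3N, THF, 0 °C → rt; then 28, DMAP, toluene, rt
Reagents that add atoms: none
Why: Yamaguchi esterification: DMAP transfers the aliphatic acyl group of the mixed anhydride to the equatorial secondary C8 alcohol, with retention at C8 and at the acid α-centre.

Step 21
Reactants: 33 bis-silyl ether
Product: 34 (3aR,4S,6R,7R,7aR)-6-ethenyl-7-(3-hydroxyprop-1-en-2-yl)-6-methyl-3-methylidene-2-oxooctahydro-1-benzofuran-4-yl (2R)-3-hydroxy-2-methylpropanoate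
Conditions: HF·pyridine, pyridine, THF, 0 °C → rt
Reagents that add atoms: none
Why: Buffered acidic fluoride removes both silyl ethers without base, so the methylene lactone and the β-hydroxy ester should not suffer conjugate addition, acyl migration or elimination.

**Compound list**

1 | prop-2-yn-1-ol | C#CCO | starting material
2 | bromomagnesium (2Z)-3-(bromomagnesio)-2-methylprop-2-en-1-olate | C/C(CO[Mg]Br)=C/[Mg]Br | intermediate (not isolated)
3 | (2Z)-3-iodo-2-methylprop-2-en-1-ol | C/C(CO)=C/I | intermediate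
4 | tert-butyl{[(2Z)-3-iodo-2-methylprop-2-en-1-yl]oxy}diphenylsilane | C/C(CO[Si](c1ccccc1)(c1ccccc1)C(C)(C)C)=C/I | intermediate
5 | {(1Z)-3-[(tert-butyldiphenylsilyl)oxy]-2-methylprop-1-en-1-yl}lithium | C/C(CO[Si](c1ccccc1)(c1ccccc1)C(C)(C)C)=C/[Li] | intermediate (not isolated)
6 | tert-butyl{[(2Z)-2-methyl-3-(4,4,5,5-tetramethyl-1,3,2-dioxaborolan-2-yl)prop-2-en-1-yl]oxy}diphenylsilane | C/C(CO[Si](c1ccccc1)(c1ccccc1)C(C)(C)C)=C/B1OC(C)(C)C(C)(C)O1 | intermediate
7 | ethyl but-2-ynoate | CC#CC(=O)OCC | starting material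
8 | (1,3-dioxolan-2-ylmethyl)magnesium bromide | Br[Mg]CC1OCCO1 | starting material
9 | ethyl (2E)-4-(1,3-dioxolan-2-yl)-3-methylbut-2-enoate | CCOC(=O)/C=C(\C)CC1OCCO1 | intermediate
10 | (2E)-4-(1,3-dioxolan-2-yl)-3-methylbut-2-en-1-ol | OC/C=C(\C)CC1OCCO1 | intermediate
11 | (2E)-4-(1,3-dioxolan-2-yl)-3-methylbut-2-en-1-yl diethyl phosphate | CCOP(=O)(OCC)OC/C=C(\C)CC1OCCO1 | intermediate
12 | tert-butyl{[(2Z,4R)-4-(1,3-dioxolan-2-ylmethyl)-2,4-dimethylhexa-2,5-dien-1-yl]oxy}diphenylsilane | C=C[C@@](C)(CC1OCCO1)/C=C(/C)CO[Si](c1ccccc1)(c1ccccc1)C(C)(C)C | intermediate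
13 | (3R,4Z)-6-[(tert-butyldiphenylsilyl)oxy]-3-ethenyl-3,5-dimethylhex-4-enal | C=C[C@@](C)(CC=O)/C=C(/C)CO[Si](c1ccccc1)(c1ccccc1)C(C)(C)C | intermediate
14 | 4-tert-butoxy-4-oxobutanoic acid | OC(=O)CCC(=O)OC(C)(C)C | starting material
15 | (4R)-4-benzyl-1,3-oxazolidin-2-one | O=C1N[C@H](Cc2ccccc2)CO1 | starting material
16 | 4-tert-butoxy-4-oxobutanoic 2,2-dimethylpropanoic anhydride | CC(C)(C)C(=O)OC(=O)CCC(=O)OC(C)(C)C | intermediate (not isolated)
17 | tert-butyl 4-[(4R)-4-benzyl-2-oxo-1,3-oxazolidin-3-yl]-4-oxobutanoate | O=C1OC[C@@H](Cc2ccccc2)N1C(=O)CCC(=O)OC(C)(C)C | intermediate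
18 | Z dibutylboron enolate of 17 | CCCCB(CCCC)O/C(=C\CC(=O)OC(C)(C)C)N1C(=O)OC[C@H]1Cc1ccccc1 | intermediate (not isolated)
19 | tert-butyl (3R,4S,6R,7Z)-3-{[(4R)-4-benzyl-2-oxo-1,3-oxazolidin-3-yl]carbonyl}-9-[(tert-butyldiphenylsilyl)oxy]-6-ethenyl-4-hydroxy-6,8-dimethylnon-7-enoate | O=C1OC[C@@H](Cc2ccccc2)N1C(=O)[C@H](CC(=O)OC(C)(C)C)[C@@H](O)C[C@](C)(C=C)/C=C(/C)CO[Si](c1ccccc1)(c1ccccc1)C(C)(C)C | intermediate
20 | tert-butyl (3R,4S,6R,7Z)-3-{[(4R)-4-benzyl-2-oxo-1,3-oxazolidin-3-yl]carbonyl}-9-[(tert-butyldiphenylsilyl)oxy]-6-ethenyl-6,8-dimethyl-4-[(triethylsilyl)oxy]non-7-enoate | O=C1OC[C@@H](Cc2ccccc2)N1C(=O)[C@H](CC(=O)OC(C)(C)C)[C@@H](O[Si](CC)(CC)CC)C[C@](C)(C=C)/C=C(/C)CO[Si](c1ccccc1)(c1ccccc1)C(C)(C)C | intermediate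
21 | tert-butyl (3S,4S,6R,7Z)-9-[(tert-butyldiphenylsilyl)oxy]-6-ethenyl-3-(hydroxymethyl)-6,8-dimethyl-4-[(triethylsilyl)oxy]non-7-enoate | OC[C@H](CC(=O)OC(C)(C)C)[C@@H](O[Si](CC)(CC)CC)C[C@](C)(C=C)/C=C(/C)CO[Si](c1ccccc1)(c1ccccc1)C(C)(C)C | intermediate
22 | tert-butyl (3R,4S,6R,7Z)-9-[(tert-butyldiphenylsilyl)oxy]-6-ethenyl-3-formyl-6,8-dimethyl-4-[(triethylsilyl)oxy]non-7-enoate | O=C[C@H](CC(=O)OC(C)(C)C)[C@@H](O[Si](CC)(CC)CC)C[C@](C)(C=C)/C=C(/C)CO[Si](c1ccccc1)(c1ccccc1)C(C)(C)C | intermediate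
23 | tert-butyl 2-[(1S,2R,3R,4R,6S)-3-{3-[(tert-butyldiphenylsilyl)oxy]prop-1-en-2-yl}-4-ethenyl-2-hydroxy-4-methyl-6-[(triethylsilyl)oxy]cyclohexyl]acetate | C=C[C@@]1(C)C[C@H](O[Si](CC)(CC)CC)[C@@H](CC(=O)OC(C)(C)C)[C@H](O)[C@H]1C(=C)CO[Si](c1ccccc1)(c1ccccc1)C(C)(C)C | intermediate
24 | (3aS,4S,6R,7R,7aR)-7-{3-[(tert-butyldiphenylsilyl)oxy]prop-1-en-2-yl}-6-ethenyl-6-methyl-4-[(triethylsilyl)oxy]hexahydro-1-benzofuran-2(3H)-one | C=C[C@@]1(C)C[C@H](O[Si](CC)(CC)CC)[C@H]2CC(=O)O[C@@H]2[C@H]1C(=C)CO[Si](c1ccccc1)(c1ccccc1)C(C)(C)C | intermediate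
25 | 3-[(dimethylamino)methyl] derivative of 24 (both C3 epimers) | C=C[C@@]1(C)C[C@H](O[Si](CC)(CC)CC)[C@H]2C(CN(C)C)C(=O)O[C@@H]2[C@H]1C(=C)CO[Si](c1ccccc1)(c1ccccc1)C(C)(C)C | intermediate (not isolated)
26 | 3-[(trimethylammonio)methyl] iodide derived from 25 | C=C[C@@]1(C)C[C@H](O[Si](CC)(CC)CC)[C@H]2C(C[N+](C)(C)C)C(=O)O[C@@H]2[C@H]1C(=C)CO[Si](c1ccccc1)(c1ccccc1)C(C)(C)C.[I-] | intermediate (not isolated)
27 | (3aS,4S,6R,7R,7aR)-7-{3-[(tert-butyldiphenylsilyl)oxy]prop-1-en-2-yl}-6-ethenyl-6-methyl-3-methylidene-4-[(triethylsilyl)oxy]hexahydro-1-benzofuran-2(3H)-one | C=C[C@@]1(C)C[C@H](O[Si](CC)(CC)CC)[C@H]2C(=C)C(=O)O[C@@H]2[C@H]1C(=C)CO[Si](c1ccccc1)(c1ccccc1)C(C)(C)C | intermediate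
28 | (3aR,4S,6R,7R,7aR)-7-{3-[(tert-butyldiphenylsilyl)oxy]prop-1-en-2-yl}-6-ethenyl-4-hydroxy-6-methyl-3-methylidenehexahydro-1-benzofuran-2(3H)-one | C=C[C@@]1(C)C[C@H](O)[C@H]2C(=C)C(=O)O[C@@H]2[C@H]1C(=C)CO[Si](c1ccccc1)(c1ccccc1)C(C)(C)C | intermediate
29 | methyl (2R)-3-hydroxy-2-methylpropanoate | COC(=O)[C@H](C)CO | starting material
30 | methyl (2R)-3-[(tert-butyldimethylsilyl)oxy]-2-methylpropanoate | COC(=O)[C@H](C)CO[Si](C)(C)C(C)(C)C | intermediate
31 | (2R)-3-[(tert-butyldimethylsilyl)oxy]-2-methylpropanoic acid | OC(=O)[C@H](C)CO[Si](C)(C)C(C)(C)C | intermediate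
32 | (2R)-3-[(tert-butyldimethylsilyl)oxy]-2-methylpropanoic 2,4,6-trichlorobenzoic anhydride | O=C(OC(=O)[C@H](C)CO[Si](C)(C)C(C)(C)C)c1c(Cl)cc(Cl)cc1Cl | intermediate (not isolated)
33 | (3aR,4S,6R,7R,7aR)-7-{3-[(tert-butyldiphenylsilyl)oxy]prop-1-en-2-yl}-6-ethenyl-6-methyl-3-methylidene-2-oxooctahydro-1-benzofuran-4-yl (2R)-3-[(tert-butyldimethylsilyl)oxy]-2-methylpropanoate | C=C[C@@]1(C)C[C@H](OC(=O)[C@H](C)CO[Si](C)(C)C(C)(C)C)[C@H]2C(=C)C(=O)O[C@@H]2[C@H]1C(=C)CO[Si](c1ccccc1)(c1ccccc1)C(C)(C)C | intermediate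
34 | (3aR,4S,6R,7R,7aR)-6-ethenyl-7-(3-hydroxyprop-1-en-2-yl)-6-methyl-3-methylidene-2-oxooctahydro-1-benzofuran-4-yl (2R)-3-hydroxy-2-methylpropanoate | C=C[C@@]1(C)C[C@H](OC(=O)[C@H](C)CO)[C@H]2C(=C)C(=O)O[C@@H]2[C@H]1C(=C)CO | target

**Step count**

Total: 21 steps. Longest linear sequence: 15 steps (steps 4–8, 10–17, 20, 21).

**Steps most likely to fail**

1. Step 7 (allylic substitution). Transfer of the hindered Z-trisubstituted alkenyl group to the γ-carbon may be slow, so that linear substitution or protodeboronation takes over, or facial control at C10 may be poor. The fallback is a sigmatropic route that sets out from 4 and 7 and comes back at 19. Alkenyllithium 5 (from 4 as in step 3) is converted with CuI into the alkenylcopper reagent and added syn to 7 to give ethyl (2E,4Z)-6-[(tert-butyldiphenylsilyl)oxy]-3,5-dimethylhexa-2,4-dienoate F1. Reduction with iBu2AlH gives (2E,4Z)-6-[(tert-butyldiphenylsilyl)oxy]-3,5-dimethylhexa-2,4-dien-1-ol F2. A Johnson–Claisen rearrangement (triethyl orthoacetate, catalytic propanoic acid, 140 °C) builds the quaternary centre in racemic ethyl (4Z)-6-[(tert-butyldiphenylsilyl)oxy]-3-ethenyl-3,5-dimethylhex-4-enoate F3. iBu2AlH at −78 °C gives racemic (4Z)-6-[(tert-butyldiphenylsilyl)oxy]-3-ethenyl-3,5-dimethylhex-4-enal F4. The auxiliary-controlled aldol of step 10 on this racemate should give 19 together with its epimer at the quaternary centre, tert-butyl (3R,4S,6S,7Z)-3-{[(4R)-4-benzyl-2-oxo-1,3-oxazolidin-3-yl]carbonyl}-9-[(tert-butyldiphenylsilyl)oxy]-6-ethenyl-4-hydroxy-6,8-dimethylnon-7-enoate F5. The two are diastereomers and are separated by chromatography, and the route continues from 19.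

2. Step 14 (carbonyl-ene closure). The crowded alkene, inductively deactivated by the allylic silyloxy group, may react slowly. Methyl transfer from aluminium to the aldehyde, hydrogen transfer from the silyloxymethyl group through the axial-oxygen chair, or β-elimination of the C8 silyloxy group could then compete. The fallback closes the ring before C15 is oxygenated; it sets out from 11 and comes back at 23.
   - Step 7 with commercial 4,4,5,5-tetramethyl-2-(2-methylprop-1-en-1-yl)-1,3,2-dioxaborolane gives 2-[(2R)-2-ethenyl-2,4-dimethylpent-3-en-1-yl]-1,3-dioxolane F6.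
   - The operations of steps 8 and 10–13 give in turn (3R)-3-ethenyl-3,5-dimethylhex-4-enal F7, tert-butyl (3R,4S,6R)-3-{[(4R)-4-benzyl-2-oxo-1,3-oxazolidin-3-yl]carbonyl}-6-ethenyl-4-hydroxy-6,8-dimethylnon-7-enoate F8, tert-butyl (3R,4S,6R)-3-{[(4R)-4-benzyl-2-oxo-1,3-oxazolidin-3-yl]carbonyl}-6-ethenyl-6,8-dimethyl-4-[(triethylsilyl)oxy]non-7-enoate F9, tert-butyl (3S,4S,6R)-6-ethenyl-3-(hydroxymethyl)-6,8-dimethyl-4-[(triethylsilyl)oxy]non-7-enoate F10 and tert-butyl (3R,4S,6R)-6-ethenyl-3-formyl-6,8-dimethyl-4-[(triethylsilyl)oxy]non-7-enoate F11.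
   - This aldehyde has an electron-rich alkene with two equivalent methyl hydrogen donors, as in citronellal, and should close under Me2AlCl to tert-butyl 2-[(1S,2R,3S,4R,6S)-4-ethenyl-2-hydroxy-4-methyl-3-(prop-1-en-2-yl)-6-[(triethylsilyl)oxy]cyclohexyl]acetate F12.
   - Allylic oxidation of the isopropenyl methyl group (SeO2 cat., tBuOOH, CH2Cl2) gives tert-butyl 2-[(1S,2R,3R,4R,6S)-4-ethenyl-2-hydroxy-3-(3-hydroxyprop-1-en-2-yl)-4-methyl-6-[(triethylsilyl)oxy]cyclohexyl]acetate F13.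
   - Selective silylation of the primary alcohol (TBDPSCl, imidazole) gives 23.

3. Step 16 (α-methylenation). Enolisation or aminomethylation at the hindered lactone α-carbon may be incomplete, or the quaternisation and elimination sequence may stall. The fallback sets out from 24 and comes back at 27. Formylation (NaH, ethyl formate, THF) gives (3aS,4S,6R,7R,7aR)-7-{3-[(tert-butyldiphenylsilyl)oxy]prop-1-en-2-yl}-6-ethenyl-3-(hydroxymethylidene)-6-methyl-4-[(triethylsilyl)oxy]hexahydro-1-benzofuran-2(3H)-one F14. Treatment with aqueous formaldehyde and K2CO3 should then give 27 by aldol addition, formyl transfer to oxygen and loss of formate.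

Further compounds
F1 | step 7 | ethyl (2E,4Z)-6-[(tert-butyldiphenylsilyl)oxy]-3,5-dimethylhexa-2,4-dienoate | CCOC(=O)/C=C(\C)/C=C(/C)CO[Si](c1ccccc1)(c1ccccc1)C(C)(C)C
F2 | step 7 | (2E,4Z)-6-[(tert-butyldiphenylsilyl)oxy]-3,5-dimethylhexa-2,4-dien-1-ol | OC/C=C(\C)/C=C(/C)CO[Si](c1ccccc1)(c1ccccc1)C(C)(C)C
F3 | step 7 | ethyl (4Z)-6-[(tert-butyldiphenylsilyl)oxy]-3-ethenyl-3,5-dimethylhex-4-enoate (racemic) | CCOC(=O)CC(C)(C=C)/C=C(/C)CO[Si](c1ccccc1)(c1ccccc1)C(C)(C)C
F4 | step 7 | (4Z)-6-[(tert-butyldiphenylsilyl)oxy]-3-ethenyl-3,5-dimethylhex-4-enal (racemic) | C=CC(C)(CC=O)/C=C(/C)CO[Si](c1ccccc1)(c1ccccc1)C(C)(C)C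
F5 | step 7 | tert-butyl (3R,4S,6S,7Z)-3-{[(4R)-4-benzyl-2-oxo-1,3-oxazolidin-3-yl]carbonyl}-9-[(tert-butyldiphenylsilyl)oxy]-6-ethenyl-4-hydroxy-6,8-dimethylnon-7-enoate | O=C1OC[C@@H](Cc2ccccc2)N1C(=O)[C@H](CC(=O)OC(C)(C)C)[C@@H](O)C[C@@](C)(C=C)/C=C(/C)CO[Si](c1ccccc1)(c1ccccc1)C(C)(C)C
F6 | step 14 | 2-[(2R)-2-ethenyl-2,4-dimethylpent-3-en-1-yl]-1,3-dioxolane | C=C[C@@](C)(CC1OCCO1)C=C(C)C
F7 | step 14 | (3R)-3-ethenyl-3,5-dimethylhex-4-enal | C=C[C@@](C)(CC=O)C=C(C)C
F8 | step 14 | tert-butyl (3R,4S,6R)-3-{[(4R)-4-benzyl-2-oxo-1,3-oxazolidin-3-yl]carbonyl}-6-ethenyl-4-hydroxy-6,8-dimethylnon-7-enoate | O=C1OC[C@@H](Cc2ccccc2)N1C(=O)[C@H](CC(=O)OC(C)(C)C)[C@@H](O)C[C@](C)(C=C)C=C(C)C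
F9 | step 14 | tert-butyl (3R,4S,6R)-3-{[(4R)-4-benzyl-2-oxo-1,3-oxazolidin-3-yl]carbonyl}-6-ethenyl-6,8-dimethyl-4-[(triethylsilyl)oxy]non-7-enoate | O=C1OC[C@@H](Cc2ccccc2)N1C(=O)[C@H](CC(=O)OC(C)(C)C)[C@@H](O[Si](CC)(CC)CC)C[C@](C)(C=C)C=C(C)C
F10 | step 14 | tert-butyl (3S,4S,6R)-6-ethenyl-3-(hydroxymethyl)-6,8-dimethyl-4-[(triethylsilyl)oxy]non-7-enoate | OC[C@H](CC(=O)OC(C)(C)C)[C@@H](O[Si](CC)(CC)CC)C[C@](C)(C=C)C=C(C)C
F11 | step 14 | tert-butyl (3R,4S,6R)-6-ethenyl-3-formyl-6,8-dimethyl-4-[(triethylsilyl)oxy]non-7-enoate | O=C[C@H](CC(=O)OC(C)(C)C)[C@@H](O[Si](CC)(CC)CC)C[C@](C)(C=C)C=C(C)C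
F12 | step 14 | tert-butyl 2-[(1S,2R,3S,4R,6S)-4-ethenyl-2-hydroxy-4-methyl-3-(prop-1-en-2-yl)-6-[(triethylsilyl)oxy]cyclohexyl]acetate | C=C[C@@]1(C)C[C@H](O[Si](CC)(CC)CC)[C@@H](CC(=O)OC(C)(C)C)[C@H](O)[C@H]1C(C)=C
F13 | step 14 | tert-butyl 2-[(1S,2R,3R,4R,6S)-4-ethenyl-2-hydroxy-3-(3-hydroxyprop-1-en-2-yl)-4-methyl-6-[(triethylsilyl)oxy]cyclohexyl]acetate | C=C[C@@]1(C)C[C@H](O[Si](CC)(CC)CC)[C@@H](CC(=O)OC(C)(C)C)[C@H](O)[C@H]1C(=C)CO
F14 | step 16 | (3aS,4S,6R,7R,7aR)-7-{3-[(tert-butyldiphenylsilyl)oxy]prop-1-en-2-yl}-6-ethenyl-3-(hydroxymethylidene)-6-methyl-4-[(triethylsilyl)oxy]hexahydro-1-benzofuran-2(3H)-one | C=C[C@@]1(C)C[C@H](O[Si](CC)(CC)CC)[C@H]2C(=CO)C(=O)O[C@@H]2[C@H]1C(=C)CO[Si](c1ccccc1)(c1ccccc1)C(C)(C)C
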